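**Retrosynthetic overview**

1. Cyclointegrin 11 ⇐ 10 by hydrogenolysis of the 5-O- and 4'-O-benzyl ethers.
2. 10 ⇐ 8 by a one-pot double SNAr on a 2-(2,4-difluorophenyl)chromone: ring D (the oxocine) is closed last, by the bond between the tertiary side-chain oxygen and C2' of ring B; the 4'-fluoride is then exchanged for benzyloxy in the same flask.
3. Enabling feature: C2' and C4' are ortho and para to C1', and C1' sits on C2 of the pyranone ring C, whose C2=C3–C4=O unit acts as a vinylogous acyl group that carries the Meisenheimer charge onto O4. The C2=C3 bond and the C1'–C2' ring bond hold the C3 chain and the 2'-fluoride cis, and the gem-dimethyl group helps the eight-membered closure.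
4. 8 ⇐ 7 (MeMgBr) ⇐ 4 + methyl vinyl ketone (Michael addition, then cyclodehydration closes ring C) ⇐ 2 + 2,4-difluorobenzoyl chloride (C-aroylation) ⇐ 1 (monobenzylation).
5. Ring order: rings A and B come with the starting materials, ring C is formed in step 3, ring D in step 5.

Key step: step 5

Remark: the target has no stereocenter. Flavone numbering is used: ring A is the benzo ring (C5–C8), ring C the pyranone (O1, C2, C3, C4), ring B the aryl ring on C2 (primed numbers), ring D the oxocine.

**Step 1**
Reactants: 1 1-(2,6-dihydroxy-4-methoxyphenyl)ethan-1-one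
Product: 2 1-[2-(benzyloxy)-6-hydroxy-4-methoxyphenyl]ethan-1-one
Conditions: BnBr (1.05 equiv), K2CO3 (1.1 equiv), acetone, reflux
Reagents that add atoms: benzyl bromide, BrCc1ccccc1
Why: Williamson ether synthesis on a symmetrical diphenol; after the first benzylation the remaining hydroxyl is locked in a hydrogen bond to the acetyl carbonyl, which should hold back the second alkylation.

**Step 2**
Reactants: 2 1-[2-(benzyloxy)-6-hydroxy-4-methoxyphenyl]ethan-1-one; 3 2,4-difluorobenzoyl chloride
Product: 4 1-[2-(benzyloxy)-6-hydroxy-4-methoxyphenyl]-3-(2,4-difluorophenyl)propane-1,3-dione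
Conditions: LiN(SiMe3)2 (3.2 equiv), THF, −78 °C; then 3, −78 to −20 °C; 1 M HCl
Reagents that add atoms: none
Why: Claisen-type C-aroylation of the lithium enolate of an o-hydroxyacetophenone (the one-pot equivalent of the Baker–Venkataraman rearrangement); excess amide keeps phenoxide and product diketonate deprotonated, and the low temperature should keep the lithium diketonate from displacing the ortho fluoride.

**Step 3**
Reactants: 4 1-[2-(benzyloxy)-6-hydroxy-4-methoxyphenyl]-3-(2,4-difluorophenyl)propane-1,3-dione; 5 but-3-en-2-one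
Product: 7 5-(benzyloxy)-2-(2,4-difluorophenyl)-7-methoxy-3-(3-oxobutyl)-4H-chromen-4-one, via triketone Michael adduct 6 (not isolated)
Conditions: 5 (1.5 equiv), Et3N (0.2 equiv), MeCN, rt; then TsOH·H2O (0.2 equiv), toluene, 80 °C
Reagents that add atoms: none
Why: Amine-catalysed Michael addition of the 1,3-diketone at its doubly activated carbon gives 6, and acid then closes ring C by the classical cyclodehydration of an o-hydroxyaryl 1,3-diketone (hemiketal at the difluorobenzoyl carbonyl, loss of water), which also removes the stereocenter of 6.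

**Step 4**
Reactants: 7 5-(benzyloxy)-2-(2,4-difluorophenyl)-7-methoxy-3-(3-oxobutyl)-4H-chromen-4-one
Product: 8 5-(benzyloxy)-2-(2,4-difluorophenyl)-3-(3-hydroxy-3-methylbutyl)-7-methoxy-4H-chromen-4-one
Conditions: MeMgBr (1.3 equiv), LaCl3·2LiCl (0.3 equiv), THF, −78 to −40 °C; aq NH4Cl
Reagents that add atoms: methylmagnesium bromide, C[Mg]Br
Why: Chemoselective Grignard 1,2-addition, because the saturated methyl ketone is far more electrophilic than the C4 carbonyl of ring C (a vinylogous ester further deactivated by the ring A oxygens), and the lanthanum salt should suppress enolisation; the new carbinol carbon carries two methyl groups and is not a stereocenter.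

**Step 5**
Reactants: 8 5-(benzyloxy)-2-(2,4-difluorophenyl)-3-(3-hydroxy-3-methylbutyl)-7-methoxy-4H-chromen-4-one
Product: 10 5,4'-di-O-benzylcyclointegrin, via 4'-fluoro oxocine 9 (not isolated)
Conditions: KN(SiMe3)2 (1.1 equiv), THF–DMPU 4:1, 5 mM, −20 °C to rt; then PhCH2OK (from BnOH, 3 equiv, and KN(SiMe3)2, 2.5 equiv), 50 °C; AcOH quench
Reagents that add atoms: benzyl alcohol, OCc1ccccc1
Why: The potassium alkoxide of 8 adds to C2' of ring B and fluoride leaves (addition–elimination SNAr), the Meisenheimer charge at C1' being delocalised through C2=C3 onto the C4 carbonyl oxygen of ring C; potassium benzyl oxide, added only after ring D is closed, then replaces the para (4') fluoride of 9 by the same mechanism. The closest known reaction types are the intramolecular SNAr etherification of carbonyl-activated aryl fluorides to medium-ring aryl ethers and the SNAr of 2'- and 4'-fluoroflavones and fluorochalcones with N and O nucleophiles. Ring D is closed by intramolecular ipso-substitution at C2' as an eight-membered ring (O, CMe2, two CH2, C3, C2, C1', C2') that already holds four cis-locked sp2 atoms and a gem-dimethyl group; no stereocenter is formed. The step needs site selectivity for C2' over C4' and over C2 of ring C: the four-atom tether can reach only C2', the 5 mM dilution and the absence of any other nucleophile in the first stage should hold back intermolecular attack at the 4'-fluoride, and attack at the fully substituted C2 would have to build a 2,2,6,6-tetrasubstituted oxane ketal and break the pyranone conjugation. The 4'-fluorine, meta to C2', should speed the ring closure inductively before it becomes the 4'-oxygen, and the 5-O-benzyl group keeps ring A from forming a phenoxide that would switch off the acceptor.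

**Step 6**
Reactants: 10 5,4'-di-O-benzylcyclointegrin
Product: 11 cyclointegrin
Conditions: H2 (1 atm), Pd/C, EtOAc–MeOH, rt
Reagents that add atoms: none
Why: Hydrogenolysis of both benzyl aryl ethers on palladium under neutral conditions, which should leave the tetrasubstituted C2=C3 bond of ring C and the tertiary alkyl aryl ether of ring D untouched.

**Compound list**

1 | 1-(2,6-dihydroxy-4-methoxyphenyl)ethan-1-one | CC(=O)c1c(O)cc(OC)cc1O | starting material
2 | 1-[2-(benzyloxy)-6-hydroxy-4-methoxyphenyl]ethan-1-one | CC(=O)c1c(O)cc(OC)cc1OCc1ccccc1 | intermediate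
3 | 2,4-difluorobenzoyl chloride | O=C(Cl)c1ccc(F)cc1F | starting material
4 | 1-[2-(benzyloxy)-6-hydroxy-4-methoxyphenyl]-3-(2,4-difluorophenyl)propane-1,3-dione | O=C(CC(=O)c1ccc(F)cc1F)c1c(O)cc(OC)cc1OCc1ccccc1 | intermediate
5 | but-3-en-2-one (methyl vinyl ketone) | CC(=O)C=C | starting material
6 | 1-[2-(benzyloxy)-6-hydroxy-4-methoxyphenyl]-2-(2,4-difluorobenzoyl)hexane-1,5-dione (racemic, not isolated) | CC(=O)CCC(C(=O)c1ccc(F)cc1F)C(=O)c1c(O)cc(OC)cc1OCc1ccccc1 | intermediate
7 | 5-(benzyloxy)-2-(2,4-difluorophenyl)-7-methoxy-3-(3-oxobutyl)-4H-chromen-4-one | CC(=O)CCc1c(-c2ccc(F)cc2F)oc2cc(OC)cc(OCc3ccccc3)c2c1=O | intermediate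
8 | 5-(benzyloxy)-2-(2,4-difluorophenyl)-3-(3-hydroxy-3-methylbutyl)-7-methoxy-4H-chromen-4-one | CC(C)(O)CCc1c(-c2ccc(F)cc2F)oc2cc(OC)cc(OCc3ccccc3)c2c1=O | intermediate
9 | 5-O-benzyl-4'-deoxy-4'-fluorocyclointegrin (ring D closed, fluorine at C4', benzyloxy at C5; not isolated) | COc1cc(OCc4ccccc4)c2c(=O)c3c(oc2c1)-c1ccc(F)cc1OC(C)(C)CC3 | intermediate
10 | 5,4'-di-O-benzylcyclointegrin (flavone with C3 and the 2'-oxygen bridged by CH2CH2C(CH3)2, benzyloxy at C5 and C4', methoxy at C7) | COc1cc(OCc4ccccc4)c2c(=O)c3c(oc2c1)-c1ccc(OCc5ccccc5)cc1OC(C)(C)CC3 | intermediate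
11 | cyclointegrin | COc1cc(O)c2c(=O)c3c(oc2c1)-c1ccc(O)cc1OC(C)(C)CC3 | target

**Totals**

Total step count: 6. Longest linear sequence: 6 steps (1 to 11).

**Steps most likely to fail**

Step 5. The tertiary alkoxide may add to C2 of ring C instead of C2' (six-membered, endo conjugate addition), after which the pyranone opens to a stable phenoxide; it may also etherify the 4'-fluoride of a second molecule and give oligomers. Fallback, from compound 8 to compound 11, closing ring D through the other C–O bond: 8 is heated with acetohydroxamic acid and K2CO3 in DMSO at 80–100 °C. Under carbonate the tertiary alcohol stays protonated, and SNAr by the hydroxamate followed by Lossen-type fragmentation should turn both fluorides into phenols, giving 5-(benzyloxy)-2-(2,4-dihydroxyphenyl)-3-(3-hydroxy-3-methylbutyl)-7-methoxy-4H-chromen-4-one F1. Catalytic TsOH·H2O (or Amberlyst 15) in toluene at 60 °C should then ionise the tertiary alcohol, and trapping of the cation by the 2'-hydroxyl (acid-catalysed dehydrative etherification, as in chroman formation from o-(3-hydroxy-3-methylbutyl)phenols) should give 5-O-benzylcyclointegrin F2. Hydrogenolysis of F2 under the conditions of step 6 gives 11.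

Step 3. The methyl ketone of 6 may undergo aldol condensation onto an aryl ketone faster than the hemiketal dehydrates, or the diketone enolate oxygen may displace the ortho fluoride under base and close the wrong pyranone. Fallback, from compound 4 to compound 8: neutral Tsuji–Trost prenylation of 4 with methyl 3-methylbut-2-en-1-yl carbonate and catalytic Pd(PPh3)4 in THF at rt should give 1-[2-(benzyloxy)-6-hydroxy-4-methoxyphenyl]-2-(2,4-difluorobenzoyl)-5-methylhex-4-en-1-one F3. NaOAc in AcOH at 100 °C should close ring C without touching the prenyl group and give 5-(benzyloxy)-2-(2,4-difluorophenyl)-7-methoxy-3-(3-methylbut-2-en-1-yl)-4H-chromen-4-one F4. Mukaiyama hydration (Co(acac)2, PhSiH3, O2, THF–iPrOH, rt) should then place the hydroxyl at the tertiary carbon and give 8 directly, so that step 4 is bypassed.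

Step 4. The Grignard reagent may enolise the methyl ketone instead of adding, or add to ring C. Fallback, from compound 7 to compound 8: Wittig methylenation (Ph3P=CH2 from the phosphonium bromide and KN(SiMe3)2, THF, 0 °C) should give 5-(benzyloxy)-2-(2,4-difluorophenyl)-7-methoxy-3-(3-methylbut-3-en-1-yl)-4H-chromen-4-one F5, and Markovnikov Mukaiyama hydration of the 1,1-disubstituted alkene (Co(acac)2, PhSiH3, O2, THF–iPrOH, rt) should give 8.

**Further compounds**

F1 | step 5 | 5-(benzyloxy)-2-(2,4-dihydroxyphenyl)-3-(3-hydroxy-3-methylbutyl)-7-methoxy-4H-chromen-4-one | CC(C)(O)CCc1c(-c2ccc(O)cc2O)oc2cc(OC)cc(OCc3ccccc3)c2c1=O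
F2 | step 5 | 5-O-benzylcyclointegrin | COc1cc(OCc4ccccc4)c2c(=O)c3c(oc2c1)-c1ccc(O)cc1OC(C)(C)CC3
F3 | step 3 | 1-[2-(benzyloxy)-6-hydroxy-4-methoxyphenyl]-2-(2,4-difluorobenzoyl)-5-methylhex-4-en-1-one | CC(C)=CCC(C(=O)c1ccc(F)cc1F)C(=O)c1c(O)cc(OC)cc1OCc1ccccc1
F4 | step 3 | 5-(benzyloxy)-2-(2,4-difluorophenyl)-7-methoxy-3-(3-methylbut-2-en-1-yl)-4H-chromen-4-one | CC(C)=CCc1c(-c2ccc(F)cc2F)oc2cc(OC)cc(OCc3ccccc3)c2c1=O
F5 | step 4 | 5-(benzyloxy)-2-(2,4-difluorophenyl)-7-methoxy-3-(3-methylbut-3-en-1-yl)-4H-chromen-4-one | CC(=C)CCc1c(-c2ccc(F)cc2F)oc2cc(OC)cc(OCc3ccccc3)c2c1=O
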